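**Retrosynthetic overview**

1. Target 12 ⇒ hydroxy diketone 9: the only ring (the oxolane) is closed last by reductive cycloetherification, which forms O1–C2 and C2–H together; C2 is set cis to the C3 side chain, C4 is equilibrated to trans, and the silyl group is removed in the same pot.
2. 9 ⇒ 1,4-diketone 7: C4–C5 bond by hydroxymethylation of the C4 methylene with formaldehyde.
3. 7 ⇒ enone 5 + aldehyde 6: C2–C3 bond by a carbene-catalysed enantioselective Stetter addition, which sets C3, the first and controlling stereocentre.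
4. 5 ⇒ bromoketone 1 + aldehyde 2: C3=C4 alkene by Wittig olefination.

Assumption (notation): Ar = 3,4,5-trimethoxyphenyl; ring atoms are numbered O1, C2 (aryl), C3 (CH2OH), C4 (aroyl), C5, so the target SMILES reads as (2R,3R,4S), with aryl and CH2OH cis and CH2OH and aroyl trans.

**Route**

Step 1
Reactants: 1 2-bromo-1-(3,4,5-trimethoxyphenyl)ethan-1-one; 2 2-[(tert-butyldimethylsilyl)oxy]acetaldehyde
Product: 5 (E)-4-[(tert-butyldimethylsilyl)oxy]-1-(3,4,5-trimethoxyphenyl)but-2-en-1-one, via phosphonium bromide 3 (not isolated), via phosphorus ylide 4 (not isolated)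
Conditions: PPh3, THF, rt; then Et3N, 2, THF, 65 °C
Reagents that add atoms: none
Why: Wittig olefination; the ketone-stabilised ylide made in the flask from 1 reacts with aldehyde 2 to give the (E)-enone selectively, and no stereocentre is formed.

Step 2
Reactants: 5 (E)-4-[(tert-butyldimethylsilyl)oxy]-1-(3,4,5-trimethoxyphenyl)but-2-en-1-one; 6 3,4,5-trimethoxybenzaldehyde
Product: 7 (2R)-2-{[(tert-butyldimethylsilyl)oxy]methyl}-1,4-bis(3,4,5-trimethoxyphenyl)butane-1,4-dione
Conditions: 6 (1.5 equiv), aminoindanol-derived N-pentafluorophenyl triazolium tetrafluoroborate (20 mol%, the enantiomer that gives (R)-7), i-Pr2NEt (20 mol%), catechol (20 mol%), toluene, 0 °C → rt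
Reagents that add atoms: none
Why: Proposed new method: an N-heterocyclic-carbene-catalysed enantioselective intermolecular Stetter reaction of an aryl aldehyde with an acyclic γ-silyloxy aryl enone, a β-alkyl acceptor class on which the asymmetric reaction has not been shown; the Breslow intermediate of 6 adds to the β-carbon of the s-cis enone in a hydrogen-bonded transition state in which the indane wall of the triazolylidene blocks one face, catechol shuttles the proton to the enolate, and the carbene is expelled to give the 1,4-diketone with C3 set as R under catalyst control; the closest known reaction type is the asymmetric intermolecular Stetter addition of aryl aldehydes to chalcones and of heteroaryl aldehydes to nitroalkenes.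

Step 3
Reactants: 7 (2R)-2-{[(tert-butyldimethylsilyl)oxy]methyl}-1,4-bis(3,4,5-trimethoxyphenyl)butane-1,4-dione
Product: 9 (2R,3RS)-2-{[(tert-butyldimethylsilyl)oxy]methyl}-3-(hydroxymethyl)-1,4-bis(3,4,5-trimethoxyphenyl)butane-1,4-dione, via lithium enolate 8 (not isolated)
Conditions: LiN(SiMe3)2 (1.05 equiv), THF, −78 °C; then CH2O (gas, from cracked paraformaldehyde), −78 → −40 °C; AcOH quench at −78 °C
Reagents that add atoms: formaldehyde, C=O
Why: Crossed aldol hydroxymethylation of a kinetic lithium enolate; the hindered amide base deprotonates the unbranched C4 methylene and not the C3 methine, the enolate adds to formaldehyde, the cold acidic quench prevents silyl migration and C3 epimerisation, and the new C4 centre forms as a mixture that is corrected in step 4 because it is alpha to the ketone.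

Step 4
Reactants: 9 (2R,3RS)-2-{[(tert-butyldimethylsilyl)oxy]methyl}-3-(hydroxymethyl)-1,4-bis(3,4,5-trimethoxyphenyl)butane-1,4-dione
Product: 12 (2R,3R,4S)-3-(hydroxymethyl)-4-(3,4,5-trimethoxybenzoyl)-2-(3,4,5-trimethoxyphenyl)oxolane, via hemiketal 10 (not isolated), via silyl ether 11 (not isolated)
Conditions: Et3SiH (4 equiv), Me3SiOTf (0.3 equiv), CH2Cl2, −78 °C; then DBU (1.5 equiv), −78 °C → rt; then HF·pyridine, THF, 0 °C → rt
Reagents that add atoms: none
Why: Acid-promoted reductive cycloetherification (ionic hydrogenation of a hemiketal-derived oxocarbenium ion), then base equilibration and fluoride desilylation; the C5 hydroxyl closes onto the C2 ketone, Et3SiH delivers hydride to the 2-aryl oxocarbenium ion on the face opposite the adjacent C3 CH2OSi group so that aryl and CH2O end up cis (2R), DBU equilibrates the epimerisable C4 centre to the trans arrangement (4S) while the C9 oxygen is still silylated, and HF·pyridine frees the alcohol.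

**Compound list**

1 | 2-bromo-1-(3,4,5-trimethoxyphenyl)ethan-1-one | COc1cc(cc(OC)c1OC)C(=O)CBr | starting material
2 | 2-[(tert-butyldimethylsilyl)oxy]acetaldehyde | O=CCO[Si](C)(C)C(C)(C)C | starting material
3 | [2-oxo-2-(3,4,5-trimethoxyphenyl)ethyl]triphenylphosphonium bromide | COc1cc(cc(OC)c1OC)C(=O)C[P+](c1ccccc1)(c1ccccc1)c1ccccc1.[Br-] | intermediate
4 | 1-(3,4,5-trimethoxyphenyl)-2-(triphenylphosphoranylidene)ethan-1-one | COc1cc(cc(OC)c1OC)C(=O)C=P(c1ccccc1)(c1ccccc1)c1ccccc1 | intermediate
5 | (E)-4-[(tert-butyldimethylsilyl)oxy]-1-(3,4,5-trimethoxyphenyl)but-2-en-1-one | COc1cc(cc(OC)c1OC)C(=O)/C=C/CO[Si](C)(C)C(C)(C)C | intermediate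
6 | 3,4,5-trimethoxybenzaldehyde | COc1cc(C=O)cc(OC)c1OC | starting material
7 | (2R)-2-{[(tert-butyldimethylsilyl)oxy]methyl}-1,4-bis(3,4,5-trimethoxyphenyl)butane-1,4-dione | COc1cc(cc(OC)c1OC)C(=O)[C@@H](CO[Si](C)(C)C(C)(C)C)CC(=O)c1cc(OC)c(OC)c(OC)c1 | intermediate
8 | lithium (3R)-3-{[(tert-butyldimethylsilyl)oxy]methyl}-4-oxo-1,4-bis(3,4,5-trimethoxyphenyl)but-1-en-1-olate (kinetic enolate of 7) | COc1cc(cc(OC)c1OC)C(=O)[C@@H](CO[Si](C)(C)C(C)(C)C)C=C(O[Li])c1cc(OC)c(OC)c(OC)c1 | intermediate
9 | (2R,3RS)-2-{[(tert-butyldimethylsilyl)oxy]methyl}-3-(hydroxymethyl)-1,4-bis(3,4,5-trimethoxyphenyl)butane-1,4-dione | COc1cc(cc(OC)c1OC)C(=O)[C@@H](CO[Si](C)(C)C(C)(C)C)C(CO)C(=O)c1cc(OC)c(OC)c(OC)c1 | intermediate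
10 | (3R)-3-{[(tert-butyldimethylsilyl)oxy]methyl}-2-hydroxy-4-(3,4,5-trimethoxybenzoyl)-2-(3,4,5-trimethoxyphenyl)oxolane (C2 and C4 epimers) | COc1cc(C(=O)C2COC(O)(c3cc(OC)c(OC)c(OC)c3)[C@H]2CO[Si](C)(C)C(C)(C)C)cc(OC)c1OC | intermediate
11 | (2R,3R,4S)-3-{[(tert-butyldimethylsilyl)oxy]methyl}-4-(3,4,5-trimethoxybenzoyl)-2-(3,4,5-trimethoxyphenyl)oxolane | COc1cc(C(=O)[C@@H]2CO[C@@H](c3cc(OC)c(OC)c(OC)c3)[C@H]2CO[Si](C)(C)C(C)(C)C)cc(OC)c1OC | intermediate
12 | (2R,3R,4S)-3-(hydroxymethyl)-4-(3,4,5-trimethoxybenzoyl)-2-(3,4,5-trimethoxyphenyl)oxolane = [(3S,4R,5R)-4-(hydroxymethyl)-5-(3,4,5-trimethoxyphenyl)oxolan-3-yl](3,4,5-trimethoxyphenyl)methanone | COc1cc(C(=O)[C@@H]2CO[C@@H](c3cc(OC)c(OC)c(OC)c3)[C@H]2CO)cc(OC)c1OC | target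

**Step count and risks**

Total steps: 4. Longest linear sequence: 4 (1 → 5 → 7 → 9 → 12).

The three steps most likely to fail:

Step 2 (the proposed Stetter reaction). The risks are low rate or low enantioselectivity with a β-alkyl enone, competing benzoin formation, and base-induced loss of silanol from the product. The fallback uses known chemistry, sets out from 1 and comes back at 7. A visible-light, amine-catalysed enantioselective α-alkylation of commercial 3-[(tert-butyldimethylsilyl)oxy]propanal with bromoketone 1 (diarylprolinol silyl ether catalyst, 2,6-lutidine, methyl tert-butyl ether, rt; enamine/bromoketone donor–acceptor photoactivation) gives (2R)-2-{[(tert-butyldimethylsilyl)oxy]methyl}-4-oxo-4-(3,4,5-trimethoxyphenyl)butanal F1. Aldehyde-selective addition of (3,4,5-trimethoxyphenyl)magnesium bromide in THF at −78 °C gives (3R)-3-{[(tert-butyldimethylsilyl)oxy]methyl}-4-hydroxy-1,4-bis(3,4,5-trimethoxyphenyl)butan-1-one F2 as a mixture of carbinol epimers. Dess–Martin oxidation in CH2Cl2 then returns diketone 7.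

Step 3 (hydroxymethylation). The risks are competing enolisation at C3, double addition of formaldehyde, retro-aldol or dehydration of the β-hydroxy ketone, and silyl migration between the two CH2O arms, which would erode enantiopurity. The fallback sets out from 7 and comes back at 9. The same kinetic enolate is alkylated with benzyl chloromethyl ether (THF, −78 °C) to give (2RS,3R)-2-[(benzyloxy)methyl]-3-{[(tert-butyldimethylsilyl)oxy]methyl}-1,4-bis(3,4,5-trimethoxyphenyl)butane-1,4-dione F3. Neutral hydrogenolysis of the benzyl ether (H2, Pd/C, ethyl acetate, rt) then unmasks the primary alcohol to give 9 without ever generating an aldolate.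

Step 4 (reductive cycloetherification and desilylation). The risks are insufficient facial selectivity at C2, loss of C3 integrity through the cyclic enol ether, and over-reduction of the benzylic ether or the ketone. The fallback sets out from 9 and comes back at 11, and replaces ionic hydride transfer by radical hydrogen-atom transfer. Thioketalisation with thiophenol (Me3SiOTf cat., CH2Cl2, −78 °C) gives (3R)-3-{[(tert-butyldimethylsilyl)oxy]methyl}-2-(phenylsulfanyl)-4-(3,4,5-trimethoxybenzoyl)-2-(3,4,5-trimethoxyphenyl)oxolane F4. Bu3SnH with azobisisobutyronitrile in toluene at 80 °C cleaves the C–S bond, and the C2 benzylic radical takes up hydrogen opposite the C3 side chain. After DBU equilibration this gives silyl ether 11, which is desilylated with HF·pyridine as in step 4.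

**Further compounds**

F1 | step 2 | (2R)-2-{[(tert-butyldimethylsilyl)oxy]methyl}-4-oxo-4-(3,4,5-trimethoxyphenyl)butanal | O=C[C@@H](CO[Si](C)(C)C(C)(C)C)CC(=O)c1cc(OC)c(OC)c(OC)c1
F2 | step 2 | (3R)-3-{[(tert-butyldimethylsilyl)oxy]methyl}-4-hydroxy-1,4-bis(3,4,5-trimethoxyphenyl)butan-1-one (carbinol epimers) | COc1cc(cc(OC)c1OC)C(O)[C@@H](CO[Si](C)(C)C(C)(C)C)CC(=O)c1cc(OC)c(OC)c(OC)c1
F3 | step 3 | (2RS,3R)-2-[(benzyloxy)methyl]-3-{[(tert-butyldimethylsilyl)oxy]methyl}-1,4-bis(3,4,5-trimethoxyphenyl)butane-1,4-dione | COc1cc(cc(OC)c1OC)C(=O)[C@@H](CO[Si](C)(C)C(C)(C)C)C(COCc1ccccc1)C(=O)c1cc(OC)c(OC)c(OC)c1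
F4 | step 4 | (3R)-3-{[(tert-butyldimethylsilyl)oxy]methyl}-2-(phenylsulfanyl)-4-(3,4,5-trimethoxybenzoyl)-2-(3,4,5-trimethoxyphenyl)oxolane (C2 and C4 epimers) | COc1cc(C(=O)C2COC(Sc4ccccc4)(c3cc(OC)c(OC)c(OC)c3)[C@H]2CO[Si](C)(C)C(C)(C)C)cc(OC)c1OC
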